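# Proposed synthesis of CNP0277472.2 (briarane tetraacetate 42) by ozonolytic opening of a hydrophenanthrene

## Analysis of the target

Target 42 is a briarane. A cyclohexene (ring C: C1, C10–C14) is trans-fused along C1–C10 to a ten-membered carbocycle (C1–C10). A γ-lactone (C7–O–C19–C17–C8) is fused to the large ring along C7–C8.

There are eight stereocentres: C1, C2, C7, C8, C9, C10, C14 and C17.
- Quaternary C1 carries the C15 methyl (taken as β), H10 is α, and the C14 acetate is α (anti to the methyl).
- The C9 oxygen lies on the methyl face, and the C2 oxygen is 1,3-anti to the C14 oxygen across C1.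
- The tertiary C8 hydroxyl is trans to the C9 oxygen and cis to the C7 lactone oxygen on the ten-membered ring, and the C17 methyl is cis to the C8 hydroxyl on the lactone.

The C5=C6 olefin is ring-cis (C4 and C7 on the same side) and carries the acetoxymethyl carbon C16.

Sensitive groups are the four acetates, the tertiary β-hydroxy lactone (retro-aldol; acyl shift from O7 to a free O9), the allylic C7–O bond and two trisubstituted olefins.

The synthesis is hard for two reasons. Direct closure of the medium ring is strained, and its keto intermediates are prone to transannular reactions. The quaternary C1 is flanked by three stereocentres (C2, C10, C14).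

The plan rests on one feature. C2 and C7 are both oxygenated and stand 1,6 to each other in the ten-membered ring. Joining them on paper gives two six-membered rings: C2–C7 (a benzene pattern with C16 on C5, para to C2) and C1–C2–C7–C8–C9–C10. The whole skeleton apart from C17–C19 is therefore that of a hydrophenanthrene.

## Retrosynthetic reasoning

**42 to 41 to 40.** Only acyl C–O bonds and protecting groups are cut. The acetates cannot survive the enolate chemistry that builds the lactone, so they go on last from pentaol 41, which comes from the silyl- and acetonide-protected lactone 40. The forward acetylation has to leave the tertiary C8 hydroxyl free, which its hindrance should ensure.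

**40 to 38.** The lactone C19–O7 bond is cut and C7 is taken back to a ketone. This gives hydroxy keto ester 38, and makes the lactone a consequence of a single carbonyl reduction. The forward reduction must be 1,2-selective and must put the C7 oxygen trans to the C17 side chain. The C9 oxygen must still be silylated so that it cannot compete for C19.

**38 to 36 to 32 + 34.** The C8–O bond and then the C8–C17 bond are cut. Both are formed at the α'-carbon of the C7 ketone of enone 32: alkylation with triflate 34 (made from 33) gives 36, and oxidation of its enolate gives 38. Cutting here uses the carbonyl that the key step delivers, and lets C17 arrive with its configuration already fixed in 34. Other cuts (for example an aldol at a C8 ketone) would need a carbonyl transposition first.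

**32 to 31 to 30 to 29.** The C5=C6 olefin of 32 is moved back to C4=C5 (31), the acetonide is removed (30), and the C2 carbinol is traced to a ketone (29). The order is chosen so that the C2 ketone is reduced under non-basic conditions, directed by the free C14 hydroxyl, before any base meets the 1,6-dione. This sets C2 by an internal delivery and removes the danger of transannular aldol in the later base steps.

**29 to 26 (key disconnection).** C2 and C7 of dione 29 are reconnected as a tetrasubstituted olefin shared by two six-membered rings, which gives tricyclic 1,4-diene 26. Nothing else in the molecule offers a way to make the ten-membered ring without a ring-closing C–C bond formation. The forward step only has to cleave the most electron-rich of three olefins.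

**26 to 25 to 24.** The silyl group on O16 is removed, and the 1,4-diene is recognised as the dissolving-metal reduction product of arene 24. The substitution pattern of the arene (carbon substituents at C2, C5, C7) dictates exactly the C2=C7 and C4=C5 olefins needed.

**24 to 21 to 18 to 17.** C16 is cut from the arene, leaving bromide 21 as a placeholder. The C10–H bond and the C11=C12 olefin of 21 are traced to allylic alcohol 18 by a reductive 1,3-transposition, and 18 to β-hydroxy enone 17. This places both the ring-fusion hydrogen and the olefin with one operation from an enone.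

**17 to 15 to 13 to 12 to 10.** The C14–O bond is cut to dienone 15 (conjugate addition of a boron nucleophile, then oxidation). The extra olefin of 15 goes back to enone 13, and the C9–O bond is cut to enone 10 (γ-oxidation through the dienol ether 11, giving 12). Both oxygens are thus introduced on a rigid enone whose facial preferences are those of steroidal enones.

**10 to 9 to 4 + 6.** Ring C is opened by a retro-Robinson annulation: the C10=C11 bond (aldol) and the C1–C14 bond (Michael addition to 6) are cut. The quaternary C1 is set in the Michael step by the chiral amine 5.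

**4 to 2 + 3 to 1.** The tetralone is cut at its two ring bonds to ethylene, leaving acid chloride 2 and acid 1.

## Alternatives that were turned down

**Alternative 1:** The C1–C10 ring-fusion bond is cut, leading back to the fourteen-membered epoxy lactone A2. In the forward step a Lewis acid opens the C1–C14 epoxide at tertiary C1, C10 of the (Z)-C10=C11 olefin attacks C1 across the ring, and the C11 cation loses a C12 proton. The six- and ten-membered rings of A1 appear together.
- For it: one step forms the C1–C10 bond, two rings and three stereocentres (C1, C10, C14), with lactone, acetates and C16 oxygen already in place. After the cyclisation it is far shorter than the chosen endgame, and on that count it is the stronger plan.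
- Against it: A2 is itself a densely functionalised macrocycle whose preparation is at least as long as the chosen route up to its key step. The cation has several exits (1,2-shifts, loss of a C20 proton to an exocyclic olefin, attack through C11), and the trans fusion depends on which conformer of a floppy fourteen-membered ring reacts. The Lewis acid must also spare an allylic lactone and three acetates.
- What the chosen route offers instead: C1, C9, C10 and C14 are set on rigid six-membered rings by precedented reactions, and the medium ring appears without any bond-forming cyclisation.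

**Alternative 2:** Ring C is cut at C1–C14 (together with C2–O), leading back to the acyclic oxime A4. In the forward step the nitrile oxide generated by a hypochlorite oxidant adds across the (E)-C1=C2 olefin to give the ring C isoxazoline A3.
- For it: the cycloaddition is stereospecific, so the C1/C2 relationship follows from olefin geometry. Here it is stronger than the chosen route, where C2 comes from a directed reduction on a medium ring. A4 is easy to assemble from small pieces.
- Against it: the step builds only ring C. The ten-membered ring still has to be closed later by a real C–C bond formation against transannular strain, so the main difficulty is postponed and not solved. N–O cleavage and adjustment of C14 add steps, and a trisubstituted dipolarophile invites dimerisation of the nitrile oxide.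
- Comparison: the chosen route gets both carbocycles from one cheap aromatic nucleus and spends no step on macrocyclisation.

**Alternative 3:** The C9–C10 bond is cut, leading back to the thirteen-membered allylic ether A6. In the forward step an alkyllithium base deprotonates C9; the carbanion attacks C10 while the C12–O bond breaks, so the ring contracts to the ten-membered carbocycle A5 with the C11=C12 olefin and a C9 hydroxyl.
- For it: the medium ring arises by contraction of an easier, larger ring, which is about as good an answer to ring strain as the chosen scission. C9 and C10 are set together in an ordered five-membered transition state with chirality transfer from C12.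
- Against it: A6 must already contain quaternary C1 with both neighbouring oxygens. The C9 anion is conjugated with the 5,7-diene, so the site of C–C bond formation is uncertain, and C12–H is a competing acidic position. Four silyl ethers must survive a strong base. After the contraction the C7=C8 olefin of A5 must be oxidised selectively beside two other olefins to reach the lactone.
- Comparison: the chosen route reaches the ring with fewer stereochemical unknowns and from simpler materials.

Key step: step 14

**Conventions.** Atoms are numbered as in the target (C1–C20) throughout. In names of the tricyclic compounds, phenanthrene locants are used (C1 = 4a; C2–C7 = 4b, 5, 6, 7, 8, 8a; C8 = 9; C9 = 10; C10 = 10a; C11–C14 = 1–4). β is the face of the C15 (4a) methyl; α is the opposite face. For the ten-membered compounds the descriptors of C9, C10 and C14 are carried over, and C2, C7 and C8 are described relative to their neighbours.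

**Assumption.** The sense of induction in step 3 is taken to follow the established model for chiral imines of α-substituted cyclanones, which calls for the (R)-amine; were it opposite for this tetralone, the (S)-amine would be used and nothing else changes.

## Route

Step 1
Reactants: 1 2-(4-bromophenyl)propanoic acid (racemic)
Product: 2 2-(4-bromophenyl)propanoyl chloride
Conditions: (COCl)2, DMF (cat.), CH2Cl2, 0 °C → rt
Reagents that add atoms: oxalyl chloride, ClC(=O)C(=O)Cl
Why: Standard conversion of the acid into its chloride through the chloroiminium catalyst formed from DMF; the benzylic stereocentre is of no consequence because it is planarised in step 3.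

Step 2
Reactants: 2 2-(4-bromophenyl)propanoyl chloride; 3 ethylene
Product: 4 6-bromo-1-methyl-3,4-dihydronaphthalen-2(1H)-one (racemic)
Conditions: ethylene (1 atm), AlCl3, CH2Cl2, −10 °C → rt
Reagents that add atoms: none
Why: Friedel–Crafts acylation of ethylene followed by cyclialkylation of the β-chloroethyl ketone onto the ring (the usual 2-tetralone synthesis); closure can only occur ortho to the side chain, so bromine ends up para to the ring-fusion carbon that becomes C2.

Step 3
Reactants: 4 6-bromo-1-methyl-3,4-dihydronaphthalen-2(1H)-one; 5 (R)-1-phenylethylamine; 6 ethyl vinyl ketone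
Product: 9 (R)-6-bromo-1-methyl-1-(3-oxopentyl)-3,4-dihydronaphthalen-2(1H)-one, via secondary enamine 7 (not isolated), via adduct ketimine 8 (not isolated)
Conditions: 5, p-TsOH (cat.), toluene, reflux (−H2O); then 6, THF, rt; then 20% aq. AcOH, rt
Reagents that add atoms: water, O
Why: Deracemising Michael addition of a chiral secondary enamine: condensation with 5 erases the C1 stereocentre in the conjugated enamine 7, which adds to 6 in a compact aza-ene-like transition state on the face away from the phenyl group of the auxiliary. This sets the quaternary C1 (R, C15 β), and hydrolysis of 8 returns the amine.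

Step 4
Reactants: 9 (R)-6-bromo-1-methyl-1-(3-oxopentyl)-3,4-dihydronaphthalen-2(1H)-one
Product: 10 (S)-7-bromo-1,4a-dimethyl-4,4a,9,10-tetrahydrophenanthren-2(3H)-one
Conditions: NaOMe, MeOH, 0 → 60 °C
Reagents that add atoms: none
Why: Second stage of the Robinson annulation: the ethyl ketone enolises toward C11, adds to the C10 carbonyl, and the aldol loses water to the conjugated C10=C11 enone; C1 is not affected.

Step 5
Reactants: 10 (S)-7-bromo-1,4a-dimethyl-4,4a,9,10-tetrahydrophenanthren-2(3H)-one
Product: 12 7-bromo-10β-hydroxy-1,4aβ-dimethyl-4,4a,9,10-tetrahydrophenanthren-2(3H)-one, via ethyl dienol ether 11 (not isolated)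
Conditions: HC(OEt)3, p-TsOH (cat.), EtOH–dioxane, rt; then mCPBA, aq. THF, 0 °C
Reagents that add atoms: mCPBA, OOC(=O)c1cccc(Cl)c1
Why: The enone is converted into its heteroannular dienol ether 11, which the peracid attacks at the terminal γ-carbon C9, as in the 6β-hydroxylation of steroidal 3,5-dienol ethers. Stereoelectronically controlled axial attack places the hydroxyl on the face of the C15 methyl (9β).

Step 6
Reactants: 12 7-bromo-10β-hydroxy-1,4aβ-dimethyl-4,4a,9,10-tetrahydrophenanthren-2(3H)-one
Product: 13 7-bromo-10β-(tert-butyldimethylsilyloxy)-1,4aβ-dimethyl-4,4a,9,10-tetrahydrophenanthren-2(3H)-one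
Conditions: TBSOTf, 2,6-lutidine, CH2Cl2, −78 → 0 °C
Reagents that add atoms: TBSOTf, CC(C)(C)[Si](C)(C)OS(=O)(=O)C(F)(F)F
Why: Silylation of the hindered axial alcohol with the silyl triflate; it blocks isomerisation of the γ-hydroxy enone to a 1,4-diketone and later keeps the C9 oxygen from directing hydride or competing in the lactonisation.

Step 7
Reactants: 13 7-bromo-10β-(tert-butyldimethylsilyloxy)-1,4aβ-dimethyl-4,4a,9,10-tetrahydrophenanthren-2(3H)-one
Product: 15 7-bromo-10β-(tert-butyldimethylsilyloxy)-1,4aβ-dimethyl-9,10-dihydrophenanthren-2(4aH)-one, via lithium dienolate 14 (not isolated)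
Conditions: LiN(iPr)2, THF, −78 °C; then PhS(Cl)=NtBu, −78 °C
Reagents that add atoms: none
Why: Mukaiyama dehydrogenation: kinetic deprotonation at C13 gives the cross-conjugated dienolate 14, which is sulfenylated at carbon and undergoes syn elimination at low temperature to introduce C13=C14. No palladium is used, so the aryl bromide is untouched.

Step 8
Reactants: 15 7-bromo-10β-(tert-butyldimethylsilyloxy)-1,4aβ-dimethyl-9,10-dihydrophenanthren-2(4aH)-one
Product: 17 7-bromo-4α-hydroxy-10β-(tert-butyldimethylsilyloxy)-1,4aβ-dimethyl-4,4a,9,10-tetrahydrophenanthren-2(3H)-one, via C14 pinacol boronate 16 (not isolated)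
Conditions: B2pin2, CuCl (5 mol %), Xantphos, NaOtBu (cat.), MeOH, THF, rt; then NaBO3·4H2O, THF–H2O, rt
Reagents that add atoms: sodium perborate, [Na+].[O-]OB=O
Why: Copper-catalysed conjugate borylation of the less substituted enone arm (C13=C14; the other arm is fully substituted at its β-carbon), then oxidation of the C–B bond with retention. The boryl group enters C14 axially on the α face, anti to the C15 methyl and away from the peri hydrogen at C3, the 1α mode of addition known for steroidal 1,4-dien-3-ones.

Step 9
Reactants: 17 7-bromo-4α-hydroxy-10β-(tert-butyldimethylsilyloxy)-1,4aβ-dimethyl-4,4a,9,10-tetrahydrophenanthren-2(3H)-one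
Product: 18 7-bromo-10β-(tert-butyldimethylsilyloxy)-1,4aβ-dimethyl-2,3,4,4a,9,10-hexahydrophenanthrene-2β,4α-diol
Conditions: Me4NBH(OAc)3, MeCN–AcOH (1:1), −30 °C
Reagents that add atoms: none
Why: Evans–Saksena reduction: the C14 hydroxyl binds the acetoxyborohydride and delivers hydride internally to the α face of C12, giving the 1,3-anti (12β,14α) diol. The reagent does not reduce the enone conjugatively and leaves bromide and silyl ether alone.

Step 10
Reactants: 18 7-bromo-10β-(tert-butyldimethylsilyloxy)-1,4aβ-dimethyl-2,3,4,4a,9,10-hexahydrophenanthrene-2β,4α-diol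
Product: 21 7-bromo-10β-(tert-butyldimethylsilyloxy)-1,4aβ-dimethyl-3,4,4a,9,10,10aα-hexahydrophenanthren-4α-ol, via sulfonylhydrazine 19 (not isolated), via allylic diazene 20 (not isolated)
Conditions: 2-O2NC6H4SO2NHNH2, PPh3, DEAD, N-methylmorpholine, −30 °C → rt
Reagents that add atoms: none
Why: Reductive 1,3-transposition of an allylic alcohol: Mitsunobu displacement of the allylic 12β-hydroxyl by the sulfonylhydrazide with inversion gives 19, and loss of sulfinate gives the 12α-diazene 20. Its retro-ene loss of N2 transfers hydrogen suprafacially to the α face of C10 while the olefin moves to C11=C12, so H10 is set trans to the C15 methyl. The neopentylic axial C14 hydroxyl is too hindered to enter the Mitsunobu reaction.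

Step 11
Reactants: 21 7-bromo-10β-(tert-butyldimethylsilyloxy)-1,4aβ-dimethyl-3,4,4a,9,10,10aα-hexahydrophenanthren-4α-ol
Product: 24 10β-(tert-butyldimethylsilyloxy)-7-(hydroxymethyl)-1,4aβ-dimethyl-3,4,4a,9,10,10aα-hexahydrophenanthren-4α-ol, via aryllithium 22 (not isolated), via aldehyde 23 (not isolated)
Conditions: tBuLi (3.1 equiv), THF, −78 °C; DMF; then MeOH, NaBH4, 0 °C
Reagents that add atoms: N,N-dimethylformamide, CN(C)C=O
Why: Bromine–lithium exchange (the first equivalent of tBuLi deprotonates the C14 hydroxyl), formylation of 22 with DMF, and in situ borohydride reduction of 23. This installs C16 at the alcohol oxidation level while the position is still aromatic, where no regiochemical question arises.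

Step 12
Reactants: 24 10β-(tert-butyldimethylsilyloxy)-7-(hydroxymethyl)-1,4aβ-dimethyl-3,4,4a,9,10,10aα-hexahydrophenanthren-4α-ol
Product: 25 10β-(tert-butyldimethylsilyloxy)-7-(hydroxymethyl)-1,4aβ-dimethyl-3,4,4a,5,8,9,10,10aα-octahydrophenanthren-4α-ol
Conditions: n-BuLi (2.05 equiv), THF, −78 °C; then Li, NH3(l), tBuOH, −78 → −40 °C; NH4Cl
Reagents that add atoms: none
Why: Birch reduction: the three carbon-substituted ring positions (C2, C5, C7) stay sp2 and the para-related unsubstituted C3 and C6 are protonated, which leaves exactly C2=C7 and C4=C5. The benzylic hydroxyl is carried as its lithium alkoxide, whose oxide cannot leave, with tBuOH as the only proton source. The isolated C11=C12 olefin and the silyl ether are inert.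

Step 13
Reactants: 25 10β-(tert-butyldimethylsilyloxy)-7-(hydroxymethyl)-1,4aβ-dimethyl-3,4,4a,5,8,9,10,10aα-octahydrophenanthren-4α-ol
Product: 26 10β-(tert-butyldimethylsilyloxy)-7-[(tert-butyldimethylsilyloxy)methyl]-1,4aβ-dimethyl-3,4,4a,5,8,9,10,10aα-octahydrophenanthren-4α-ol
Conditions: TBSCl (1.05 equiv), imidazole, CH2Cl2, 0 °C
Reagents that add atoms: TBSCl, CC(C)(C)[Si](C)(C)Cl
Why: Selective silylation of the primary allylic alcohol; the axial neopentylic C14 hydroxyl does not react with the silyl chloride under these conditions and is kept free to direct step 15.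

Step 14
Reactants: 26 10β-(tert-butyldimethylsilyloxy)-7-[(tert-butyldimethylsilyloxy)methyl]-1,4aβ-dimethyl-3,4,4a,5,8,9,10,10aα-octahydrophenanthren-4α-ol
Product: 29 14α-hydroxy-9β,16-bis(tert-butyldimethylsilyloxy)-17,18,19-trinorbriara-4,11-diene-2,7-dione, via primary ozonide 27 (not isolated), via ozonide 28 (not isolated)
Conditions: O3 (1.0 equiv, Sudan Red 7B end point), NaHCO3, CH2Cl2, −78 °C; then Me2S, −78 °C → rt
Reagents that add atoms: ozone, [O-][O+]=O
Why: Ozone adds as a 1,3-dipole to the most electron-rich olefin, the tetrasubstituted C2=C7 bond, to give primary ozonide 27; this fragments to a ketone and a carbonyl oxide, which recombine within the molecule to ozonide 28, and Me2S reduces 28 to the two ketones. The closest known reaction is the selective ozonolysis of the central tetrasubstituted double bond of 1,4-dienes from Birch reduction of tetralin-type arenes, which opens the bicycle to a cyclodecene-1,6-dione. No ring is closed by bond formation: the ten-membered ring appears as the common perimeter of the two six-membered rings once their shared C2–C7 link is cut, so no penalty of a medium-ring cyclisation is paid. No stereocentre is formed; C1, C9, C10 and C14 are carried over unchanged and the ring-cis geometry of C4=C5 is inherited from the cyclohexadiene. The selectivity needed is chemoselectivity among three olefins. C2=C7 is tetrasubstituted, whereas C4=C5 and C11=C12 are trisubstituted and C4=C5 is further deactivated by its allylic silyloxy group, so one equivalent of ozone at −78 °C with the dye as end-point indicator should be consumed by C2=C7 first. Neutral reductive work-up at low temperature avoids the acid or base that would trigger transannular aldol reaction of the 1,6-dione, and 29 is used without storage.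

Step 15
Reactants: 29 14α-hydroxy-9β,16-bis(tert-butyldimethylsilyloxy)-17,18,19-trinorbriara-4,11-diene-2,7-dione
Product: 30 2,14α-dihydroxy-9β,16-bis(tert-butyldimethylsilyloxy)-17,18,19-trinorbriara-4,11-dien-7-one (2-OH 1,3-anti to 14-OH)
Conditions: Me4NBH(OAc)3, MeCN–AcOH (1:1), −30 °C
Reagents that add atoms: none
Why: Evans–Saksena reduction again: only the C2 ketone has a free β-hydroxyl (C14–OH), so hydride is delivered internally to C2 and gives the 1,3-anti diol, which is the C2 configuration of the target. The C7 ketone, whose neighbouring C9 oxygen is silylated, is not reduced, and the two ketones are differentiated before any base is used.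

Step 16
Reactants: 30 2,14α-dihydroxy-9β,16-bis(tert-butyldimethylsilyloxy)-17,18,19-trinorbriara-4,11-dien-7-one
Product: 31 9β,16-bis(tert-butyldimethylsilyloxy)-2,14-O-isopropylidene-17,18,19-trinorbriara-4,11-dien-7-one
Conditions: 2-methoxypropene, PPTS (cat.), CH2Cl2, 0 °C
Reagents that add atoms: 2-methoxypropene, COC(C)=C
Why: Acid-catalysed acetal exchange ties the anti-1,3-diol up as a six-membered acetonide and pulls the C2 hydroxyl out of any transannular hemiketal with C7; the primary silyl ether survives the brief exposure to the weak acid at 0 °C.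

Step 17
Reactants: 31 9β,16-bis(tert-butyldimethylsilyloxy)-2,14-O-isopropylidene-17,18,19-trinorbriara-4,11-dien-7-one
Product: 32 9β,16-bis(tert-butyldimethylsilyloxy)-2,14-O-isopropylidene-17,18,19-trinorbriara-5,11-dien-7-one
Conditions: DBU (0.1 equiv), CH2Cl2, 0 °C → rt
Reagents that add atoms: none
Why: Base-catalysed olefin migration through the C6 dienolate, reprotonated at C4, gives the thermodynamically favoured conjugated trisubstituted enone; the ring-cis geometry (C4 and C7 on the same side) is the more stable one in a cyclodecenone. With C2 now a protected carbinol there is no second carbonyl for a transannular aldol.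

Step 18
Reactants: 33 methyl (R)-lactate
Product: 34 methyl (R)-2-(trifluoromethylsulfonyloxy)propanoate
Conditions: Tf2O, 2,6-lutidine, CH2Cl2, −78 → 0 °C
Reagents that add atoms: triflic anhydride, O=S(=O)(OS(=O)(=O)C(F)(F)F)C(F)(F)F
Why: Sulfonylation at oxygen; the C–O bond of the stereocentre is not touched, so the triflate keeps the (R) configuration.

Step 19
Reactants: 32 9β,16-bis(tert-butyldimethylsilyloxy)-2,14-O-isopropylidene-17,18,19-trinorbriara-5,11-dien-7-one; 34 methyl (R)-2-(trifluoromethylsulfonyloxy)propanoate
Product: 36 methyl (17R)-9β,16-bis(tert-butyldimethylsilyloxy)-2,14-O-isopropylidene-7-oxobriara-5,11-dien-19-oate (C8 epimers), via lithium enolate 35 (not isolated)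
Conditions: LiN(iPr)2, THF, −78 °C; then 34, −78 → −40 °C
Reagents that add atoms: none
Why: Kinetic deprotonation of the enone at the α'-carbon C8 gives the cross-conjugated enolate 35, which is alkylated at carbon by the very reactive α-triflyloxy ester in an SN2 reaction with inversion; this forms C8–C17 and sets C17 (R). The configuration at C8 does not matter because C8 is planarised again in step 20.

Step 20
Reactants: 36 methyl (17R)-9β,16-bis(tert-butyldimethylsilyloxy)-2,14-O-isopropylidene-7-oxobriara-5,11-dien-19-oate
Product: 38 methyl (17R)-8-hydroxy-9β,16-bis(tert-butyldimethylsilyloxy)-2,14-O-isopropylidene-7-oxobriara-5,11-dien-19-oate, via potassium enolate 37 (not isolated)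
Conditions: KN(SiMe3)2, THF, −78 °C; then 2-(phenylsulfonyl)-3-phenyloxaziridine, −78 °C; AcOH
Reagents that add atoms: 2-(phenylsulfonyl)-3-phenyloxaziridine, O=S(=O)(N1OC1c1ccccc1)c1ccccc1
Why: The only ketone α-hydrogen, H8, is removed by the hindered potassium amide and enolate 37 is hydroxylated by the N-sulfonyloxaziridine. With H9 eclipsing the enolate plane (allylic strain) the C9–C10 ring bond stands perpendicular and the oxidant approaches anti to it on the exposed face, which places the new hydroxyl trans to the C9 oxygen as in the target. A potassium enolate is used because it does not add to the sulfonimine by-product.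

Step 21
Reactants: 38 methyl (17R)-8-hydroxy-9β,16-bis(tert-butyldimethylsilyloxy)-2,14-O-isopropylidene-7-oxobriara-5,11-dien-19-oate
Product: 40 8-hydroxy-9β,16-bis(tert-butyldimethylsilyloxy)-2,14-O-isopropylidenebriara-5,11-dien-19,7-olide, via hydroxy ester 39 (not isolated)
Conditions: NaBH4, CeCl3·7H2O, MeOH, −78 °C; then PPTS (cat.), PhH, 40 °C
Reagents that add atoms: none
Why: Luche reduction gives 1,2-reduction of the enone; cerium chelated between the C7 carbonyl and the C8 hydroxyl fixes the conformation and hydride arrives from the face opposite to the C8–C9 ring bond. This gives the C7 alcohol cis to the C8 hydroxyl and trans to the C17 side chain, and hydroxy ester 39 then closes to the γ-lactone under mild acid; since the C9 oxygen is still silylated, only the C7 oxygen can acylate.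

Step 22
Reactants: 40 8-hydroxy-9β,16-bis(tert-butyldimethylsilyloxy)-2,14-O-isopropylidenebriara-5,11-dien-19,7-olide
Product: 41 2,8,9,14,16-pentahydroxybriara-5,11-dien-19,7-olide
Conditions: 48% aq. HF, MeCN, 0 °C → rt
Reagents that add atoms: none
Why: Fluoride-assisted cleavage of both silyl ethers and acid hydrolysis of the acetonide in one operation (an anti-1,3-diol acetonide is a strained twist-boat and hydrolyses readily); the lactone and the tertiary alcohol should be stable to aqueous HF at room temperature.

Step 23
Reactants: 41 2,8,9,14,16-pentahydroxybriara-5,11-dien-19,7-olide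
Product: 42 2,9,14,16-tetraacetoxy-8-hydroxybriara-5,11-dien-19,7-olide (CNP0277472.2)
Conditions: Ac2O, pyridine, DMAP (cat.), 0 °C → rt
Reagents that add atoms: acetic anhydride, CC(=O)OC(C)=O
Why: Acetylation of the primary and the three secondary hydroxyls; the tertiary C8 hydroxyl, flanked by three substituted carbons, should not be acylated under these conditions.

## Compound list

1 | 2-(4-bromophenyl)propanoic acid (racemic) | CC(C(=O)O)c1ccc(Br)cc1 | starting material
2 | 2-(4-bromophenyl)propanoyl chloride (racemic) | CC(C(=O)Cl)c1ccc(Br)cc1 | intermediate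
3 | ethylene | C=C | starting material
4 | 6-bromo-1-methyl-3,4-dihydronaphthalen-2(1H)-one (racemic) | CC1C(=O)CCc2cc(Br)ccc12 | intermediate
5 | (R)-1-phenylethylamine | C[C@@H](N)c1ccccc1 | starting material
6 | ethyl vinyl ketone (pent-1-en-3-one) | CCC(=O)C=C | starting material
7 | secondary enamine: 6-bromo-1-methyl-N-[(R)-1-phenylethyl]-3,4-dihydronaphthalen-2-amine | CC1=C(N[C@H](C)c2ccccc2)CCc2cc(Br)ccc12 | intermediate
8 | adduct ketimine: 1-[(1R)-6-bromo-1-methyl-2-{[(R)-1-phenylethyl]imino}-1,2,3,4-tetrahydronaphthalen-1-yl]pentan-3-one | CCC(=O)CC[C@@]1(C)C(=N[C@H](C)c2ccccc2)CCc2cc(Br)ccc12 | intermediate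
9 | (R)-6-bromo-1-methyl-1-(3-oxopentyl)-3,4-dihydronaphthalen-2(1H)-one | CCC(=O)CC[C@@]1(C)C(=O)CCc2cc(Br)ccc12 | intermediate
10 | (S)-7-bromo-1,4a-dimethyl-4,4a,9,10-tetrahydrophenanthren-2(3H)-one (4a-methyl = C15, β) | CC1=C2CCc3cc(Br)ccc3[C@@]2(C)CCC1=O | intermediate
11 | ethyl dienol ether: 7-bromo-2-ethoxy-1,4aβ-dimethyl-3,4,4a,9-tetrahydrophenanthrene | CCOC1=C(C)C2=CCc3cc(Br)ccc3[C@@]2(C)CC1 | intermediate
12 | 7-bromo-10β-hydroxy-1,4aβ-dimethyl-4,4a,9,10-tetrahydrophenanthren-2(3H)-one | CC1=C2[C@H](O)Cc3cc(Br)ccc3[C@@]2(C)CCC1=O | intermediate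
13 | 7-bromo-10β-(tert-butyldimethylsilyloxy)-1,4aβ-dimethyl-4,4a,9,10-tetrahydrophenanthren-2(3H)-one | CC1=C2[C@H](O[Si](C)(C)C(C)(C)C)Cc3cc(Br)ccc3[C@@]2(C)CCC1=O | intermediate
14 | lithium dienolate of 13 (O–Li on C12, C12=C13) | CC1=C2[C@H](O[Si](C)(C)C(C)(C)C)Cc3cc(Br)ccc3[C@@]2(C)CC=C1O[Li] | intermediate
15 | 7-bromo-10β-(tert-butyldimethylsilyloxy)-1,4aβ-dimethyl-9,10-dihydrophenanthren-2(4aH)-one | CC1=C2[C@H](O[Si](C)(C)C(C)(C)C)Cc3cc(Br)ccc3[C@@]2(C)C=CC1=O | intermediate
16 | C14 pinacol boronate: 7-bromo-10β-(tert-butyldimethylsilyloxy)-1,4aβ-dimethyl-4α-(4,4,5,5-tetramethyl-1,3,2-dioxaborolan-2-yl)-4,4a,9,10-tetrahydrophenanthren-2(3H)-one | CC1=C2[C@H](O[Si](C)(C)C(C)(C)C)Cc3cc(Br)ccc3[C@@]2(C)[C@@H](B4OC(C)(C)C(C)(C)O4)CC1=O | intermediate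
17 | 7-bromo-4α-hydroxy-10β-(tert-butyldimethylsilyloxy)-1,4aβ-dimethyl-4,4a,9,10-tetrahydrophenanthren-2(3H)-one | CC1=C2[C@H](O[Si](C)(C)C(C)(C)C)Cc3cc(Br)ccc3[C@@]2(C)[C@@H](O)CC1=O | intermediate
18 | 7-bromo-10β-(tert-butyldimethylsilyloxy)-1,4aβ-dimethyl-2,3,4,4a,9,10-hexahydrophenanthrene-2β,4α-diol | CC1=C2[C@H](O[Si](C)(C)C(C)(C)C)Cc3cc(Br)ccc3[C@@]2(C)[C@@H](O)C[C@@H]1O | intermediate
19 | sulfonylhydrazine: N-[7-bromo-4α-hydroxy-10β-(tert-butyldimethylsilyloxy)-1,4aβ-dimethyl-2,3,4,4a,9,10-hexahydrophenanthren-2α-yl]-2-nitrobenzenesulfonohydrazide | CC1=C2[C@H](O[Si](C)(C)C(C)(C)C)Cc3cc(Br)ccc3[C@@]2(C)[C@@H](O)C[C@H]1N(N)S(=O)(=O)c1ccccc1[N+](=O)[O-] | intermediate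
20 | allylic diazene: 7-bromo-2α-diazenyl-10β-(tert-butyldimethylsilyloxy)-1,4aβ-dimethyl-2,3,4,4a,9,10-hexahydrophenanthren-4α-ol | CC1=C2[C@H](O[Si](C)(C)C(C)(C)C)Cc3cc(Br)ccc3[C@@]2(C)[C@@H](O)C[C@H]1N=N | intermediate
21 | 7-bromo-10β-(tert-butyldimethylsilyloxy)-1,4aβ-dimethyl-3,4,4a,9,10,10aα-hexahydrophenanthren-4α-ol | Brc1ccc2c(c1)C[C@@H](O[Si](C)(C)C(C)(C)C)[C@H]1C(C)=CC[C@H](O)[C@]21C | intermediate
22 | aryllithium (lithium alkoxide) from 21, lithium in place of bromine | [Li]c1ccc2c(c1)C[C@@H](O[Si](C)(C)C(C)(C)C)[C@H]1C(C)=CC[C@H](O[Li])[C@]21C | intermediate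
23 | aldehyde: 7-formyl analogue of 21 | O=Cc1ccc2c(c1)C[C@@H](O[Si](C)(C)C(C)(C)C)[C@H]1C(C)=CC[C@H](O)[C@]21C | intermediate
24 | 10β-(tert-butyldimethylsilyloxy)-7-(hydroxymethyl)-1,4aβ-dimethyl-3,4,4a,9,10,10aα-hexahydrophenanthren-4α-ol | OCc1ccc2c(c1)C[C@@H](O[Si](C)(C)C(C)(C)C)[C@H]1C(C)=CC[C@H](O)[C@]21C | intermediate
25 | 10β-(tert-butyldimethylsilyloxy)-7-(hydroxymethyl)-1,4aβ-dimethyl-3,4,4a,5,8,9,10,10aα-octahydrophenanthren-4α-ol (olefins C11=C12, C2=C7, C4=C5) | OCC1=CCC2=C(C1)C[C@@H](O[Si](C)(C)C(C)(C)C)[C@H]1C(C)=CC[C@H](O)[C@]21C | intermediate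
26 | 10β-(tert-butyldimethylsilyloxy)-7-[(tert-butyldimethylsilyloxy)methyl]-1,4aβ-dimethyl-3,4,4a,5,8,9,10,10aα-octahydrophenanthren-4α-ol (tricyclic 1,4-diene, key-step precursor) | CC(C)(C)[Si](C)(C)OCC1=CCC2=C(C1)C[C@@H](O[Si](C)(C)C(C)(C)C)[C@H]1C(C)=CC[C@H](O)[C@]21C | intermediate
27 | primary ozonide: 1,2,3-trioxolane across C2–C7 of 26 (face not specified) | CC(C)(C)[Si](C)(C)OCC1=CCC2(OOO3)C3(C1)C[C@@H](O[Si](C)(C)C(C)(C)C)[C@H]1C(C)=CC[C@H](O)[C@]21C | intermediate
28 | ozonide: 1,2,4-trioxolane joining C2 and C7 through –O– and –O–O– (configuration at C2 and C7 not specified) | CC(C)(C)[Si](C)(C)OC/C1=C/CC(O3)(OO4)[C@@]2(C)[C@@H](O)CC=C(C)[C@@H]2[C@H](O[Si](C)(C)C(C)(C)C)CC34C1 | intermediate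
29 | 14α-hydroxy-9β,16-bis(tert-butyldimethylsilyloxy)-17,18,19-trinorbriara-4,11-diene-2,7-dione (C4=C5 ring-cis, C15 β, H10 α) | CC(C)(C)[Si](C)(C)OC/C1=C/CC(=O)[C@@]2(C)[C@@H](O)CC=C(C)[C@@H]2[C@H](O[Si](C)(C)C(C)(C)C)CC(=O)C1 | intermediate
30 | 2,14α-dihydroxy-9β,16-bis(tert-butyldimethylsilyloxy)-17,18,19-trinorbriara-4,11-dien-7-one (2-OH 1,3-anti to 14-OH) | CC(C)(C)[Si](C)(C)OC/C1=C/C[C@H](O)[C@@]2(C)[C@@H](O)CC=C(C)[C@@H]2[C@H](O[Si](C)(C)C(C)(C)C)CC(=O)C1 | intermediate
31 | 9β,16-bis(tert-butyldimethylsilyloxy)-2,14-O-isopropylidene-17,18,19-trinorbriara-4,11-dien-7-one | CC(C)(C)[Si](C)(C)OC/C1=C/C[C@H](O3)[C@@]2(C)[C@@H](OC3(C)C)CC=C(C)[C@@H]2[C@H](O[Si](C)(C)C(C)(C)C)CC(=O)C1 | intermediate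
32 | 9β,16-bis(tert-butyldimethylsilyloxy)-2,14-O-isopropylidene-17,18,19-trinorbriara-5,11-dien-7-one (C5=C6 ring-cis) | CC(C)(C)[Si](C)(C)OC/C1=C/C(=O)C[C@@H](O[Si](C)(C)C(C)(C)C)[C@H]2C(C)=CC[C@H](OC3(C)C)[C@]2(C)[C@@H](O3)CC1 | intermediate
33 | methyl (R)-lactate | C[C@@H](O)C(=O)OC | starting material
34 | methyl (R)-2-(trifluoromethylsulfonyloxy)propanoate | C[C@@H](OS(=O)(=O)C(F)(F)F)C(=O)OC | intermediate
35 | lithium enolate of 32 (O–Li on C7, C7=C8) | CC(C)(C)[Si](C)(C)OC/C1=C/C(O[Li])=C[C@@H](O[Si](C)(C)C(C)(C)C)[C@H]2C(C)=CC[C@H](OC3(C)C)[C@]2(C)[C@@H](O3)CC1 | intermediate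
36 | methyl (17R)-9β,16-bis(tert-butyldimethylsilyloxy)-2,14-O-isopropylidene-7-oxobriara-5,11-dien-19-oate (C8 epimers) | CC(C)(C)[Si](C)(C)OC/C1=C/C(=O)C([C@@H](C)C(=O)OC)[C@@H](O[Si](C)(C)C(C)(C)C)[C@H]2C(C)=CC[C@H](OC3(C)C)[C@]2(C)[C@@H](O3)CC1 | intermediate
37 | potassium enolate of 36 (O–K on C7, C7=C8) | CC(C)(C)[Si](C)(C)OC/C1=C/C(O[K])=C([C@@H](C)C(=O)OC)[C@@H](O[Si](C)(C)C(C)(C)C)[C@H]2C(C)=CC[C@H](OC3(C)C)[C@]2(C)[C@@H](O3)CC1 | intermediate
38 | methyl (17R)-8-hydroxy-9β,16-bis(tert-butyldimethylsilyloxy)-2,14-O-isopropylidene-7-oxobriara-5,11-dien-19-oate (8-OH trans to 9-O) | CC(C)(C)[Si](C)(C)OC/C1=C/C(=O)[C@@](O)([C@@H](C)C(=O)OC)[C@@H](O[Si](C)(C)C(C)(C)C)[C@H]2C(C)=CC[C@H](OC3(C)C)[C@]2(C)[C@@H](O3)CC1 | intermediate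
39 | hydroxy ester: methyl (17R)-7,8-dihydroxy-9β,16-bis(tert-butyldimethylsilyloxy)-2,14-O-isopropylidenebriara-5,11-dien-19-oate (7-OH cis to 8-OH) | CC(C)(C)[Si](C)(C)OC/C1=C/[C@H](O)[C@@](O)([C@@H](C)C(=O)OC)[C@@H](O[Si](C)(C)C(C)(C)C)[C@H]2C(C)=CC[C@H](OC3(C)C)[C@]2(C)[C@@H](O3)CC1 | intermediate
40 | 8-hydroxy-9β,16-bis(tert-butyldimethylsilyloxy)-2,14-O-isopropylidenebriara-5,11-dien-19,7-olide | CC(C)(C)[Si](C)(C)OC/C1=C/[C@@H]2OC(=O)[C@H](C)[C@@]2(O)[C@@H](O[Si](C)(C)C(C)(C)C)[C@H]2C(C)=CC[C@H](OC3(C)C)[C@]2(C)[C@@H](O3)CC1 | intermediate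
41 | 2,8,9,14,16-pentahydroxybriara-5,11-dien-19,7-olide | OC/C1=C/[C@@H]2OC(=O)[C@H](C)[C@@]2(O)[C@@H](O)[C@H]2C(C)=CC[C@H](O)[C@]2(C)[C@@H](O)CC1 | intermediate
42 | 2,9,14,16-tetraacetoxy-8-hydroxybriara-5,11-dien-19,7-olide (CNP0277472.2) | CC(=O)OC/C1=C/[C@@H]2OC(=O)[C@H](C)[C@@]2(O)[C@@H](OC(C)=O)[C@H]2C(C)=CC[C@H](OC(C)=O)[C@]2(C)[C@@H](OC(C)=O)CC1 | target

## Step count and least certain steps

Total step count: 23. Longest linear sequence: 22 steps (steps 1–17 and 19–23 from acid 1); step 18 is a one-step branch from 33.

**Step 14 (key step).** The process most likely to fail is chemoselection: once conversion is high, ozone may begin to cleave the C11=C12 or the C4=C5 olefin. The 1,6-dione may also undergo transannular aldol reaction if the work-up is not kept neutral and cold. Fallback: starting from 26, the tetrasubstituted olefin is epoxidised with mCPBA (1.0 equiv, NaHCO3, CH2Cl2, −40 °C). A peracid discriminates more strongly in favour of the most substituted olefin, and the homoallylic C14 hydroxyl can assist. This gives the 2,7-epoxide F1. Periodic acid (H5IO6, wet THF, 0 °C) then cleaves the epoxide through the diol to the two ketones, and the route is rejoined at 29.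

**Step 19.** The enolate 35 carries a silyloxy group on the β-carbon, so β-elimination to a C8=C9 enone can compete with alkylation. The hard triflate may also alkylate at oxygen, and the enolate carbon is hindered. Fallback: starting from 32, the enolate is trapped as it forms (LiN(iPr)2 with Me3SiCl present, THF, −78 °C) to give the trimethylsilyl enol ether F2, which cannot eliminate. Cyclopropanation of this most electron-rich olefin with methyl 2-diazopropanoate under Rh2(O2CCPh3)4 catalysis gives the siloxycyclopropane ester F3. Fluoride-induced ring opening (Et3N·3HF, THF) breaks the C7–C17 bond and gives the γ-keto ester as a C17 mixture. The (17R) isomer is separated, and the route is rejoined at 36.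

**Step 20.** Deprotonation may occur at the wrong site (the γ-positions C4 or C16, or the ester α-carbon C17, with loss of the C17 configuration). The oxidant may attack the other face of the enolate if the ring adopts a different conformation. The product alkoxide can undergo retro-aldol cleavage if it is not quenched cold. Fallback: starting from 36, soft enolisation (Me3SiOTf, Et3N, CH2Cl2, −78 → 0 °C) gives the tetrasubstituted silyl enol ether F4 without a free enolate. Rubottom oxidation with dimethyldioxirane (acetone, −78 °C) and mild acidic work-up deliver the tertiary α-hydroxy ketone, and the route is rejoined at 38.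

**Step 10.** The displacement at C12 has to pass the axial C14 hydroxyl on the α face and may be slow, allowing elimination to a diene or SN2' attack. Any C12 epimer carried from step 9 would be translated into the cis ring fusion. Fallback: starting from dienone 15, nucleophilic epoxidation of the less substituted enone arm (H2O2, NaOH, MeOH, 0 °C) from the α face gives the 13α,14α-epoxy enone F5. Wharton transposition (N2H4·H2O, AcOH cat., MeOH) turns it into the 14α-hydroxy homoannular diene F6. A (naphthalene)Cr(CO)3-catalysed 1,4-hydrogenation (H2, THF, 45 °C) adds hydrogen to C10 and C13 from the less hindered α face and leaves the C11=C12 olefin. The route is rejoined at 21, and steps 8 and 9 are not needed.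

**Step 12.** Hydrogenolysis of the benzylic C–O bond can compete if the alkoxide is protonated during the reduction. Over-reduction or base-induced conjugation of the 1,4-diene is also possible. Fallback: starting from bromide 21, a Kumada coupling with (isopropoxydimethylsilyl)methylmagnesium chloride (NiCl2(dppp) cat., THF; one extra equivalent deprotonates the C14 hydroxyl) gives the benzylsilane F7, which has no benzylic oxygen. Birch reduction (Li, NH3, tBuOH) gives the allylsilane 1,4-diene F8. Tamao oxidation (H2O2, KF, KHCO3, THF–MeOH) replaces silicon by hydroxyl without moving the olefin, and the route is rejoined at 25.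

Further compounds
F1 | step 14 | 2,7-epoxide of 26 (epoxide across the former C2=C7 olefin, face not specified) | CC(C)(C)[Si](C)(C)OCC1=CCC2(O3)C3(C1)C[C@@H](O[Si](C)(C)C(C)(C)C)[C@H]1C(C)=CC[C@H](O)[C@]21C
F2 | step 19 | trimethylsilyl enol ether of 32 (C7–OSiMe3, C7=C8) | CC(C)(C)[Si](C)(C)OC/C1=C/C(O[Si](C)(C)C)=C[C@@H](O[Si](C)(C)C(C)(C)C)[C@H]2C(C)=CC[C@H](OC3(C)C)[C@]2(C)[C@@H](O3)CC1
F3 | step 19 | siloxycyclopropane ester (cyclopropane C7–C8–C17; C7 carries OSiMe3, C17 carries methyl and CO2Me; diastereomer mixture) | CC(C)(C)[Si](C)(C)OC/C1=C/C4(O[Si](C)(C)C)C(C4(C)C(=O)OC)[C@@H](O[Si](C)(C)C(C)(C)C)[C@H]2C(C)=CC[C@H](OC3(C)C)[C@]2(C)[C@@H](O3)CC1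
F4 | step 20 | trimethylsilyl enol ether of 36 (C7–OSiMe3, tetrasubstituted C7=C8) | CC(C)(C)[Si](C)(C)OC/C1=C/C(O[Si](C)(C)C)=C([C@@H](C)C(=O)OC)[C@@H](O[Si](C)(C)C(C)(C)C)[C@H]2C(C)=CC[C@H](OC3(C)C)[C@]2(C)[C@@H](O3)CC1
F5 | step 10 | 13α,14α-epoxy enone: 7-bromo-3α,4α-epoxy-10β-(tert-butyldimethylsilyloxy)-1,4aβ-dimethyl-4,4a,9,10-tetrahydrophenanthren-2(3H)-one | CC1=C2[C@H](O[Si](C)(C)C(C)(C)C)Cc3cc(Br)ccc3[C@@]2(C)[C@H]4O[C@H]4C1=O
F6 | step 10 | 7-bromo-10β-(tert-butyldimethylsilyloxy)-1,4aβ-dimethyl-4,4a,9,10-tetrahydrophenanthren-4α-ol (ring C diene C10=C11, C12=C13) | CC1=C2[C@H](O[Si](C)(C)C(C)(C)C)Cc3cc(Br)ccc3[C@@]2(C)[C@@H](O)C=C1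
F7 | step 12 | benzylsilane: 7-[(isopropoxydimethylsilyl)methyl] analogue of 21 | CC(C)O[Si](C)(C)Cc1ccc2c(c1)C[C@@H](O[Si](C)(C)C(C)(C)C)[C@H]1C(C)=CC[C@H](O)[C@]21C
F8 | step 12 | allylsilane 1,4-diene: 7-[(isopropoxydimethylsilyl)methyl] analogue of 25 | CC(C)O[Si](C)(C)CC1=CCC2=C(C1)C[C@@H](O[Si](C)(C)C(C)(C)C)[C@H]1C(C)=CC[C@H](O)[C@]21C
A1 | alternative 1 | bicyclic 14-hydroxy lactone with the target skeleton and a C8 triethylsilyl ether | CC(=O)OC/C1=C/[C@@H]2OC(=O)[C@H](C)[C@@]2(O[Si](CC)(CC)CC)[C@@H](OC(C)=O)[C@H]2C(C)=CC[C@H](O)[C@]2(C)[C@@H](OC(C)=O)CC1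
A2 | alternative 1 | fourteen-membered C1–C14 epoxy lactone with (Z)-C10=C11 olefin | CC(=O)OC/C1=C/[C@@H]2OC(=O)[C@H](C)[C@@]2(O[Si](CC)(CC)CC)[C@@H](OC(C)=O)/C=C(C)\CC[C@@H]3O[C@]3(C)[C@@H](OC(C)=O)CC1
A3 | alternative 2 | ring C fused isoxazoline | COc1ccc(COC[C@H]2C(C)=CCC3=NO[C@@H](CCO[Si](C)(C)C(C)(C)C)[C@]23C)cc1
A4 | alternative 2 | acyclic C14 aldoxime with (E)-C1=C2 and (Z)-C11=C12 olefins | COc1ccc(COC[C@@H](/C(C)=C\CC=NO)/C(C)=C/CCO[Si](C)(C)C(C)(C)C)cc1
A5 | alternative 3 | ten-membered 9-hydroxy 5,7-diene | CC(C)(C)[Si](C)(C)OC/C1=C/C=C(\[C@@H](C)CO[Si](C)(C)C(C)(C)C)[C@@H](O)[C@H]2C(C)=CC[C@H](O[Si](C)(C)C(C)(C)C)[C@]2(C)[C@@H](O[Si](C)(C)C(C)(C)C)CC1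
A6 | alternative 3 | thirteen-membered C9–O–C12 allylic ether | CC(C)(C)[Si](C)(C)OC/C1=C/C=C(\[C@@H](C)CO[Si](C)(C)C(C)(C)C)CO[C@H]2C[C@H](O[Si](C)(C)C(C)(C)C)[C@@](C)(C=C2C)[C@@H](O[Si](C)(C)C(C)(C)C)CC1
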